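Begin at late times, where the target readings of the grey run level off and can be added up.

- target at 5.0 h, in percent of the solid substrate charged
- concentration of dissolved substrate in solution at 5.0 h, in percent of saturation

| flask | solid substrate | reagent | remark | time |
|---|---|---|---|---|
| grey | 5 mM | 10.5 mM | run made earlier |  |
| ochre | 7.5 mM | 10.5 mM | run made earlier |  |
| blue | 10 mM | 5.2 mM | run made earlier |  |
| flask | 10 mM | 10.5 mM |  | 5.0 h |

| run | time / h | target / % | dissolved substrate / % |
|---|---|---|---|
| grey | 0.500 | 13 | 24 |
| grey | 1.00 | 21 | 31 |
| grey | 1.50 | 39 | 37 |
| grey | 2.50 | 49 | 14 |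
| grey | 3.00 | 52 | 10 |
| grey | 4.00 | 50 | 10 |
| ochre | 0.500 | 11 | 17 |
| ochre | 1.00 | 14 | 22 |
| ochre | 1.50 | 22 | 23 |
| ochre | 2.50 | 36 | 32 |
| ochre | 3.00 | 45 | 29 |
| ochre | 4.00 | 46 | 23 |
| blue | 0.833 | 6 | 18 |
| blue | 1.50 | 7 | 24 |
| blue | 2.50 | 15 | 30 |
| blue | 3.00 | 17 | 31 |
| blue | 4.00 | 21 | 36 |

(standard deviation of a reading: 2 percentage points)
- solid, in amounts per volume of the solution: solid substrate
- what may be going on: target <-> isomer of the product; reagent -> side product; solid substrate <-> dissolved substrate; dissolved substrate + reagent -> target
- at the start none of the solid substrate is in solution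
- dissolved substrate means what is dissolved; the solid is not counted in it

In the grey run, target reads 52% at 3.00 h and 50% at 4.00 h, with dissolved substrate at 10%. Assume that grey's charge is wholly in solution by then, so that the remainder is isomer of the product. Define the target share as c(target) divided by c(target) plus c(isomer): these readings give 0.567.

Now bracket the flask. For the ceiling, let no reagent become side product: solid substrate is then the limiting reagent, 10 mM against 10.5 mM, and target ends at 56.7%. For the floor, let the extra solid add no target: the flask then holds what ochre's last reading shows, 3.45 mM, or 34.5%.

Ochre's target reads 45% at 3.00 h and 46% at 4.00 h while dissolved substrate still reads 23%, which points to lost reagent, so expect the flask below the ceiling. Near the floor is likelier: with isomer of the product counted by the target share, what has dissolved at 0.500 h reads 2.35 mM in grey and 2.73 mM in ochre, a factor of 1.16 against 1.50 in the charges, so in these readings supply rises less than the solid. Expect a value just above the floor.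

The forecast gives 38% and 82%, holding that the flask “should plateau slightly higher”.

The flask gives 38.6% target and 80.0% of saturation.

    target ⇌ isomer of the product (K = 0.743, k = 0.343 /min)
    reagent → side product (k = 0.00307 /min)
    solid substrate ⇌ dissolved substrate, rate k3*(cs3 - [dissolved substrate]) while solid is left; crystals form when [dissolved substrate] > cs3 (solubility = 4.10 mM, k = 0.0183 /min)
    dissolved substrate + reagent → target (k = 3.85 /M/min)

Target and isomer of the product relax with a half-life of 0.861 min, far shorter than the 5.0 h of the flask. Apply the target share to the flask: reagent charged, less the 3.1% left and 3.46 mM of side product, leaves 6.72 mM coupled, and this predicts 38.1% target. Apply it to the neighbour with 2.5 mM of solid substrate, where 0.43% of the charge remains: it predicts 56.5%, and that flask gives 57.1%.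

The earlier runs and the new flask stem from a simulated flask for substances that don't exist; noise was put on by code.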